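In this vessel D enters at a steady 0.0250 min⁻¹, as a fraction of its charge, and we ask how much of that inflow stays as X.

| setting | dusk | flask |
|---|---|---|
| D | 0.40 M (fed, over 40 min) | 0.20 M (fed, over 40 min) |
| J | 3 equiv | 3.00 equiv |
| remark | run made earlier |  |
| time |  | 2.0 h |

- dusk (time / min: X / %, D / %): 2.00: 5, 1; 6.00: 8, 5; 12.0: 15, 5; 15.0: 17, 5; 25.0: 24, 6

(each reading ± 1.5 percentage points)

- what was read earlier has a scatter of 1.5 percentage points, one standard deviation
- steps that have been proposed: D + J <-> X; D + J <-> G; J -> L
- percentages count the whole charge, also what has not yet gone in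

* time up to 2.0 h at which X stands highest
* the amount of X, in percent of the D charged, at that time

In the dusk run X rose at 0.0100 min⁻¹, as a fraction of the charge, between 2.00 min and 12.0 min, then at 0.00692 min⁻¹ up to 25.0 min, although the feed held steady. The rate thus slowed by a factor 0.692 across the 11.5 min between the middles of those spans. We read this as a loss in proportion to the X present, with a time constant of 31.3 min, the lifetime of X. With a scatter of 1.5 percentage points on each reading, this figure is rough.

Run back to the start, the rate is 0.0125 min⁻¹, about half of the inflow. Gain and loss would balance at 39.1%. We carry both figures to the flask, which has the equivalents and dosing time of the dusk run but 0.20 M of D against 0.40 M, so this is a judgement. The feed lasts 1.28 lifetimes, so our count puts X at 28.2% at the end of the feed, 0.667 h, and we expect it to fall afterwards.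

The forecast gives 30% (range 24% to 36%) at 0.72 h (range 0.62 h to 0.95 h), and says “It peaks just after feed end, then decays”.

The flask gives 29.7% at 0.674 h, when G already stands at 54.1%.

    D + J ⇌ X (K = 4.28 M⁻¹, k = 0.748 M⁻¹ min⁻¹)
    D + J ⇌ G (K = 190 M⁻¹, k = 0.264 M⁻¹ min⁻¹)
    J → L (k = 1.44 × 10⁻⁴ min⁻¹)

Letting X fall from that top with our lifetime gives 15.9% at 1.00 h, and the flask holds 16.7%.

For a neighbour flask with 1.20 equiv of J, our count has no term in J and again gives 28.2%. That neighbour flask reaches 20.9%, less than the count, so we keep this lifetime for the 3 equiv at which it was read.

The numbers in the tables were generated by integration with constants of no real substance.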